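## Structural features

The target is a C20 bromo diether on a trans-fused decalin (rings A and B, labdane numbering). Ring A carries the C4 gem-dimethyl group and next to it an equatorial secondary bromide at C3; ring B carries the angular C10 methyl and a fully substituted, oxygen-bearing C8. An eight-membered cyclic ether (ring C: C8–O–C15–C14–C13–C12–C11–C9) is fused to ring B across C8–C9, and an oxirane (ring D) spans C13–C14, with a methyl on C13. Five contiguous stereocentres line the decalin (3R,5S,8S,9S,10R, the series antipodal to sclareol), and C13 and C14 (13S,14R) sit on the far side of ring C, related to the others only through the conformation of the medium ring. At the B/C junction the ether oxygen on C8 and C11 on C9 are both equatorial and gauche to each other, and C9 is flanked by the axial methyl groups on C8 and C10, so the space around C11 is crowded on one side. The fragile groups are the trisubstituted epoxide (acid, nucleophiles), the tertiary ether at C8 (Lewis-acid ionisation) and the neopentyl-type C3 bromide, which resists base (no anti-periplanar hydrogen, hindered backside) but not radicals, strong electron donors or cationic activation. The real difficulty is ring C: an eight-membered ring closed onto a tertiary oxygen and holding a trisubstituted cis C13=C14 unit at the epoxide oxidation level, on a decalin whose absolute configuration must come from a bromonium-initiated cyclisation. The key step uses the fact that C12, C13 (with its methyl), C14 and C15 form a (Z)-2-methylbut-2-ene-1,4-diyl bridge between C11 and the C8 oxygen: ring C is the union of a 1,4-dinucleophile (O8/C11, pre-organised on ring B) and a cis 1,4-dielectrophile with the geometry of a methylbutenolide, and the C13 methyl makes the two allylic ends different.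

## Logic of the disconnections

16 is first simplified to 15 by removing the oxirane oxygen (cutting C13–O and C14–O). The epoxide is the most sensitive group and a cis-epoxide maps directly onto a cis ring olefin, so it comes last. This removes two stereocentres and leaves one olefin as the only reactive group besides the bromide. The forward step needs facial selectivity on a medium ring, which must come from the ring conformation.

15 is related to 14 by exchanging a C11–H bond for a C11–S bond. The sulfonyl group exists only to make C11 a carbon nucleophile, so its removal follows ring formation. The gain is that C11, a centre with no function in 16, becomes the handle for C–C bond formation. The forward step must cleave C–S reductively without touching C3–Br or the olefin.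

14 is cut at O8–C15 and C11–C12, the two bonds that tie the four-carbon bridge to the decalin, giving 7 and 12. This takes ring C apart into a rigid 1,4-dinucleophile and a cis 1,4-dielectrophile, removes the only medium ring and keeps olefin geometry out of the problem. The forward step must join the pieces in the right orientation and close an eight-membered ring. The carbanion is the stronger nucleophile of the dianion and will react first, so bromide is placed on the carbon next to the methyl-bearing olefin carbon (future C12) and chloride on the other end (future C15). The ring closure is then an O-alkylation whose SN2' position is the methyl-substituted C13 and is therefore blocked. The opposite halide placement would leave the closure to the carbanion, which would have an open six-membered SN2' path at C14, and it would require a hindered tertiary alkoxide to outrun an adjacent sulfonyl carbanion in the first alkylation.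

12 is traced through 11 and 10 to 8 by two functional-group interconversions (C–Cl to C–OH, CH2OH to ester) and one exchange of C–Br for the lactone C–O bond. Both the cis geometry and the difference between the two ends already exist in the five-membered ring of 8, so no olefin has to be made. The demands are a ring-opening that puts bromide on the allylic carbon, and conditions that never let the cis bromo ester or bromo alcohol close back or isomerise.

7 goes back through 6 to 4 and 5 by cutting the C11–S bond after lowering the sulfur oxidation level. The primary alcohol of 4 is the only hydroxyl that can be activated, so no protecting group is needed. The gain is a diol in which both nucleophilic sites of the key step are already in place. The forward displacement must work at a primary but β-branched carbon.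

4 is taken back through 3 to 1 by cutting C3–Br, C4–C5, C9–C10 and C8–O in one operation and the ester C–O bond in another. This is the polyene-cyclisation disconnection: both rings and all five decalin stereocentres come from an acyclic triene, with the ester as internal oxygen terminator for C8. The forward step must deliver bromine to one face of the terminal olefin and carry the cascade through to capture at C8.

## Other disconnections considered

Alternative 1: The cut removes C13 with its methyl from ring C (C12–C13 and C13–C14), leaving the seven-membered ether ketone A1 with its carbonyl at C14.
- Forward step: a Lewis acid (BF3·OEt2 or Me3Al) would promote addition of diazoethane to the C14 carbonyl and 1,2-shift of C12 with loss of N2, giving the eight-membered ketone A2 with the methyl on C13.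
- In its favour: ring C is never closed as an eight-membered ring. This is better than the chosen plan, since a seven-membered ring closes more easily and the expansion has no entropic cost. The migration sense is the expected one, because the oxygen-bearing C15 should migrate less readily than the plain methylene C12. The methyl lands on the right atom, which is equal to the chosen plan.
- Against it here: diazoethane is hazardous and must be generated for the purpose. A ketone flanked by two methylenes tends to over-homologate or give epoxide. The Lewis acid meets a tertiary ether and a neopentyl bromide that can ionise or rearrange. A2 is at the wrong oxidation pattern: the C14 carbonyl and C13–H must still be turned into the C13=C14 olefin before epoxidation, whereas the chosen key step delivers the olefin in place.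
- Comparison: on structure the plans are equal for the methyl position and Alternative 1 is better on ring-size entropy. On mechanism the chosen plan uses anionic SN2 chemistry, which suits the bromide better than diazonium and Lewis-acid chemistry. On step count A1 would need about as many steps from 4 as the chosen route needs to reach 14, so the chosen plan should be shorter by an estimated three to four steps.

Alternative 2: The single cut is C14–C15, which opens ring C to A3, a C8 methoxymethyl ether carrying at C11 a chain that ends in a (Z)-vinylsilane at C13=C14.
- Forward step: a Lewis acid (SnCl4 or TiCl4, low temperature) would ionise the acetal to the oxocarbenium ion C8–O+=CH2, and ipso attack of the vinylsilane at C14 with loss of silicon would give A4, which has the structure of 15.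
- In its favour: A4 is reached directly, so no sulfone has to be removed afterwards; this is one step fewer after ring closure and is better. Silicon fixes the position and geometry of the olefin, which is equal to what the cis dielectrophile does in the chosen plan. The hindered tertiary oxygen is alkylated in an easy intermolecular acetal formation and the ring is closed by C–C bond formation, which is arguably better than closing the ring onto a tertiary alkoxide.
- Against it here: a tertiary alkoxymethyl ether can also ionise at the C8–O bond, giving the C8 cation and ring B olefins. The Lewis acid has to spare the C3 bromide. Eight-membered closure competes with protodesilylation. A3 is not simple: the trisubstituted (Z)-vinylsilane must be built stereoselectively and attached at C11, most likely by the same kind of alkylation that the chosen plan uses.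
- Comparison: on structure the plans are equal. On mechanism the alternative is cationic where the chosen plan is anionic, and this substrate is better served by base. On step count the alternative saves the desulfonylation but spends more on A3, and should come out two to three steps longer.

Alternative 3: No bond of 16 is cut. A C11–C15 bond is added in the retrosynthetic direction, so that the eight-membered ring becomes two fused five-membered rings in the lactol A5 (C15 is a hemiketal carbon bonded to O8, OH, C14 and C11).
- Forward step: the C15 alkoxy radical, generated for example with PhI(OAc)2 and I2 under light, would cleave the shared C11–C15 bond to give the C15 lactone carbonyl and a C11 radical. Hydrogen-atom transfer would then leave the eight-membered lactone A6 with the methyl on C13.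
- In its favour: the medium ring arises by fragmentation of a compact bicyclic precursor, with no entropic penalty and no competition from smaller rings; on this point it is better than the chosen plan. The conditions are neutral, which is equal or better for the tertiary ether.
- Against it here: A5 has more rings and one more C–C bond than 16 and is clearly harder to make than 7. The C11 radical needs a hydrogen donor, and stannane donors would also remove the C3 bromine, while iodine trapping leaves a C11 iodide to reduce. A6 has the wrong oxidation pattern at three atoms: the C15 carbonyl must become a methylene and C13–C14 must be dehydrogenated before an epoxide can be introduced, which also destroys the C13 stereocentre that A5 had to carry.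
- Comparison: on structure the chosen plan maps the functionality of 16 directly and the alternative does not. On mechanism the alternative's ring formation is more reliable in itself, but its radical step conflicts with the bromide. On step count it should be the longest of the four plans.

Key step: step 8

Remark: the enantiomer of the catalyst of step 1 is chosen so that it brominates the Re face of C10 of 1, and the change of the C9 descriptor from R (2–4) to S (from 6 on) reflects CIP priorities only, not an inversion.

## Route

Step 1
Reactants: 1 (2E,6E)-farnesyl acetate
Product: 3 (3R,5S,8S,9R,10R)-3-bromo-8-hydroxydriman-11-yl acetate, via acetoxonium ion 2 (not isolated)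
Conditions: DBDMH (1.0 equiv), (ArO)2P(=S)NHSO2CF3 [(ArO)2 = 3,3'-bis(2,4,6-triisopropylphenyl)-1,1'-binaphthalene-2,2'-diolate] (10 mol %, handedness selected for the 3R product), toluene/CH2Cl2, −78 °C; then H2O, NaHCO3, Na2S2O3
Reagents that add atoms: 1,3-dibromo-5,5-dimethylhydantoin (DBDMH), CC1(C)N(Br)C(=O)N(Br)C1=O; water, O
Why: Proposed new method: a bromenium ion bound to the chiral Lewis-basic sulfur should be transferred to the Re face of C10 of the terminal, most accessible olefin; the bromonium ion is opened at C11 by the 6,7-olefin and the next cation by the 2,3-olefin through chair–chair anti additions, which fix C5, C10, C9 and C8 relative to C3, and the ester carbonyl captures the C8 cation equatorially as acetoxonium ion 2, which water opens to 3 (any 8-acetoxy-11-ol isomer converges in step 2). The closest known reaction types are the catalytic enantioselective bromonium polyene cyclisation of aryl-terminated geranyl systems with thiophosphoramide Lewis bases and DBDMH, and the racemic bromonium cyclisation of farnesyl esters; combining enantiocontrol with ester termination on a farnesyl chain is the new element.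

Step 2
Reactants: 3 (3R,5S,8S,9R,10R)-3-bromo-8-hydroxydriman-11-yl acetate
Product: 4 (3R,5S,8S,9R,10R)-3-bromodrimane-8,11-diol
Conditions: K2CO3, MeOH, rt
Reagents that add atoms: none
Why: Base-catalysed transesterification (methanolysis) removes the primary acetate and any tertiary acetate isomer. The equatorial C3 bromide has no anti-periplanar hydrogen and sits next to a quaternary carbon, so neither E2 nor SN2 should compete.

Step 3
Reactants: 4 (3R,5S,8S,9R,10R)-3-bromodrimane-8,11-diol; 5 diphenyl disulfide
Product: 6 (3R,5S,8S,9S,10R)-3-bromo-11-(phenylsulfanyl)driman-8-ol
Conditions: 5, Bu3P, pyridine, rt → 60 °C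
Reagents that add atoms: none
Why: Phosphine–disulfide thioetherification (Hata reaction): the primary C11 alcohol forms an alkoxyphosphonium ion that benzenethiolate displaces by SN2, while the tertiary C8 alcohol is too hindered to be activated. No stereocentre is touched.

Step 4
Reactants: 6 (3R,5S,8S,9S,10R)-3-bromo-11-(phenylsulfanyl)driman-8-ol
Product: 7 (3R,5S,8S,9S,10R)-3-bromo-11-(phenylsulfonyl)driman-8-ol
Conditions: mCPBA (2.2 equiv), NaHCO3, CH2Cl2, 0 °C → rt
Reagents that add atoms: 3-chloroperoxybenzoic acid (mCPBA), OOC(=O)c1cccc(Cl)c1
Why: Peracid oxidation of the sulfide through the sulfoxide to the sulfone. The molecule holds no olefin at this stage, and the tertiary alcohol and the bromide are inert.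

Step 5
Reactants: 8 4-methylfuran-2(5H)-one
Product: 10 methyl (Z)-4-bromo-3-methylbut-2-enoate, via silyl ester 9 (not isolated)
Conditions: Me3SiBr (1.5 equiv), CH2Cl2, rt → 40 °C; then MeOH, 0 °C → rt
Reagents that add atoms: bromotrimethylsilane, C[Si](C)(C)Br; methanol, CO
Why: Silyl-halide cleavage of a lactone at the alkyl–oxygen bond: O-silylation of the carbonyl makes C5 an activated allylic electrophile that bromide opens by SN2, and methanol converts silyl ester 9 to the methyl ester under the HBr present. The cis relationship of CH2Br and the ester is inherited from the ring, so the Z geometry is kept, not made.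

Step 6
Reactants: 10 methyl (Z)-4-bromo-3-methylbut-2-enoate
Product: 11 (Z)-4-bromo-3-methylbut-2-en-1-ol
Conditions: i-Bu2AlH (2.2 equiv), CH2Cl2, −78 °C; MeOH, then aq. KNaC4H4O6, cold
Reagents that add atoms: none
Why: Low-temperature 1,2-reduction of the enoate by i-Bu2AlH gives the allylic alcohol without touching the allylic bromide or the olefin geometry. The cold, non-basic work-up avoids closure of the cis bromo alkoxide to a dihydrofuran.

Step 7
Reactants: 11 (Z)-4-bromo-3-methylbut-2-en-1-ol
Product: 12 (Z)-1-bromo-4-chloro-2-methylbut-2-ene
Conditions: Ph3P, Cl3CC(O)CCl3, CH2Cl2, −20 → 0 °C
Reagents that add atoms: hexachloroacetone, ClC(Cl)(Cl)C(=O)C(Cl)(Cl)Cl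
Why: Appel-type chlorination with Ph3P and hexachloroacetone converts primary allylic alcohols to chlorides by SN2 under neutral conditions without allylic transposition or loss of Z geometry. Chloride appears only as the ion-pair partner of the alkoxyphosphonium ion, which limits bromide–chloride exchange at the other terminus.

Step 8
Reactants: 7 (3R,5S,8S,9S,10R)-3-bromo-11-(phenylsulfonyl)driman-8-ol; 12 (Z)-1-bromo-4-chloro-2-methylbut-2-ene
Product: 14 (3R,5S,8S,9S,10R,11S,13Z)-3-bromo-8,15-epoxy-11-(phenylsulfonyl)labd-13-ene, via chloro alkoxide 13 (not isolated)
Conditions: n-BuLi (2.0 equiv), THF, −78 °C; 12 (1.0 equiv), −78 → −40 °C; then HMPA, Bu4NI (10 mol %), THF (to 5 mM), −40 → 45 °C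
Reagents that add atoms: none
Why: Two equivalents of n-BuLi give the O8,C11-dianion of 7, whose sulfonyl carbanion is by far the better nucleophile and displaces the methallylic bromide of 12 by SN2 to give alkoxide 13 with the C11–C12 bond; allylic bromide typically reacts about two orders of magnitude faster than allylic chloride, which fixes the orientation of the four-carbon unit. HMPA, catalytic Bu4NI, dilution and warming then let the alkoxide close the oxocene by an 8-exo-tet Williamson displacement of the Z-allylic chloride (through the iodide), forming O8–C15. The closest known reaction types are the C-alkylation of hydroxy-sulfone dianions and the annulation of 1,4-dinucleophiles with (Z)-1,4-dihalobut-2-enes. Closure is helped by the gauche O8/C11 relationship fixed on ring B and by the cis olefin, which holds C12 and C15 about 3 Å apart, so only four single bonds have to be frozen. An SN2' closure is not open to the oxygen nucleophile because its γ-carbon is C13, fully substituted by the methyl group, whereas the opposite halide placement would leave the closure to the carbanion with an unhindered six-membered SN2' path at C14. A second C-alkylation to a cyclopentene is disfavoured because C11 would become quaternary in the cleft between the axial methyl groups on C8 and C10. C11 is set in the first alkylation and selected in the second: only the 11S epimer, with the sulfonyl group turned away from that cleft, can reach the closure geometry, and the epimers can interconvert through the carbanion under the basic closure conditions; the centre is removed in step 9. The C3 bromide (equatorial, neopentyl, unfavourable for exchange with a primary alkyllithium) should survive.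

Step 9
Reactants: 14 (3R,5S,8S,9S,10R,11S,13Z)-3-bromo-8,15-epoxy-11-(phenylsulfonyl)labd-13-ene
Product: 15 (3R,5S,8S,9S,10R,13Z)-3-bromo-8,15-epoxylabd-13-ene
Conditions: Mg (turnings, I2-activated), MeOH/THF, rt → 50 °C
Reagents that add atoms: none
Why: Reductive desulfonylation by single-electron transfer from Mg in MeOH: the arenesulfonyl group accepts the electron, benzenesulfinate leaves and the C11 radical is reduced and protonated. An unactivated secondary alkyl bromide and an isolated trisubstituted olefin should not be reduced under these conditions; the C11 stereocentre disappears.

Step 10
Reactants: 15 (3R,5S,8S,9S,10R,13Z)-3-bromo-8,15-epoxylabd-13-ene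
Product: 16 (3R,5S,8S,9S,10R,13S,14R)-3-bromo-8,15:13,14-diepoxylabdane
Conditions: mCPBA (1.1 equiv), NaHCO3, CH2Cl2, 0 °C
Reagents that add atoms: 3-chloroperoxybenzoic acid (mCPBA), OOC(=O)c1cccc(Cl)c1
Why: Prilezhaev epoxidation of the only olefin; syn addition gives the cis-13,14-epoxide. The face is set by the ring conformation: the axial methyl groups on C8 and C10 keep C12 out of their side of ring B, so the C12–C15 segment hangs to the opposite side with the vinylic methyl and hydrogen pointing that way, and the peracid attacks the outward (peripheral) olefin face, which corresponds to 13S,14R. NaHCO3 buffers the acid-labile epoxide.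

## Compound list

1 | (2E,6E)-farnesyl acetate | CC(C)=CCC/C(C)=C/CC/C(C)=C/COC(C)=O | starting material
2 | acetoxonium ion: 2-methyl-1,3-dioxan-2-ylium ring bridging O8 and O11 of (3R,5S,8S,9R,10R)-3-bromodrimane-8,11-diol | CC1(C)[C@H](Br)CC[C@]2(C)[C@@H]1CC[C@]1(C)[O+]=C(C)OC[C@@H]21 | intermediate (not isolated)
3 | (3R,5S,8S,9R,10R)-3-bromo-8-hydroxydriman-11-yl acetate | CC1(C)[C@H](Br)CC[C@]2(C)[C@@H]1CC[C@](C)(O)[C@H]2COC(C)=O | intermediate
4 | (3R,5S,8S,9R,10R)-3-bromodrimane-8,11-diol | CC1(C)[C@H](Br)CC[C@]2(C)[C@@H]1CC[C@](C)(O)[C@H]2CO | intermediate
5 | diphenyl disulfide | c1ccc(cc1)SSc1ccccc1 | starting material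
6 | (3R,5S,8S,9S,10R)-3-bromo-11-(phenylsulfanyl)driman-8-ol | CC1(C)[C@H](Br)CC[C@]2(C)[C@@H]1CC[C@](C)(O)[C@H]2CSc1ccccc1 | intermediate
7 | (3R,5S,8S,9S,10R)-3-bromo-11-(phenylsulfonyl)driman-8-ol | CC1(C)[C@H](Br)CC[C@]2(C)[C@@H]1CC[C@](C)(O)[C@H]2CS(=O)(=O)c1ccccc1 | intermediate
8 | 4-methylfuran-2(5H)-one | CC1=CC(=O)OC1 | starting material
9 | trimethylsilyl (Z)-4-bromo-3-methylbut-2-enoate | C[Si](C)(C)OC(=O)/C=C(C)\CBr | intermediate (not isolated)
10 | methyl (Z)-4-bromo-3-methylbut-2-enoate | COC(=O)/C=C(C)\CBr | intermediate
11 | (Z)-4-bromo-3-methylbut-2-en-1-ol | OC/C=C(C)\CBr | intermediate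
12 | (Z)-1-bromo-4-chloro-2-methylbut-2-ene | ClC/C=C(C)\CBr | intermediate
13 | lithium (3R,5S,8S,9S,10R,11S,13Z)-3-bromo-15-chloro-11-(phenylsulfonyl)labd-13-en-8-olate | [Li+].CC1(C)[C@H](Br)CC[C@]2(C)[C@@H]1CC[C@](C)([O-])[C@H]2[C@H](C/C(C)=C\CCl)S(=O)(=O)c1ccccc1 | intermediate (not isolated)
14 | (3R,5S,8S,9S,10R,11S,13Z)-3-bromo-8,15-epoxy-11-(phenylsulfonyl)labd-13-ene | CC1(C)[C@H](Br)CC[C@]2(C)[C@@H]1CC[C@]1(C)OC/C=C(C)\C[C@H](S(=O)(=O)c3ccccc3)[C@@H]21 | intermediate
15 | (3R,5S,8S,9S,10R,13Z)-3-bromo-8,15-epoxylabd-13-ene | CC1(C)[C@H](Br)CC[C@]2(C)[C@@H]1CC[C@]1(C)OC/C=C(C)\CC[C@@H]21 | intermediate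
16 | (3R,5S,8S,9S,10R,13S,14R)-3-bromo-8,15:13,14-diepoxylabdane | CC1(C)[C@H](Br)CC[C@]2(C)[C@@H]1CC[C@]1(C)OC[C@H]3O[C@@]3(C)CC[C@@H]21 | target

## Step count and least certain steps

Total: 10 steps. Longest linear sequence: 7 steps (steps 1–4 and 8–10); the branch to 12 has 3 steps (5–7).

Step 1 (bears the label).
- What may go wrong: the cascade may stop early, by proton loss after the first ring or at C8 in competition with capture by the ester. Face discrimination at the terminal olefin may also be weak, because the substrate lacks the arene of the substrates on which this catalysis is established.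
- Fallback, known chemistry, from 1 back to 4: 1 is cyclised without chiral catalyst by Et2SBr·SbCl5Br in MeNO2 at −25 °C with aqueous work-up, giving the racemic hydroxy acetate F1. K2CO3/MeOH gives the racemic diol F2. The primary alcohol is esterified with (1S)-camphanic chloride (pyridine, DMAP), and the two diastereomeric esters are separated by crystallisation or chromatography to give the camphanate F3 of the required enantiomer. K2CO3/MeOH then releases 4.

Step 8 (key step).
- What may go wrong: eight-membered etherification by a hindered tertiary alkoxide may be slow, which opens the way to intermolecular O-alkylation, oligomerisation or loss of HCl from the allylic chloride. The first alkylation may favour the C11 epimer of 13 that cannot close, and its equilibration may be slow.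
- Fallback, from 6 back to 14: 6 is O-allylated (KH, allyl bromide, THF; no acidic C–H competes at the sulfide stage) to the allyl ether sulfide F4. This is oxidised with (NH4)6Mo7O24/H2O2 in EtOH, which leaves the terminal olefin alone, to the allyl ether sulfone F5. Deprotonation (n-BuLi, 1 equiv) and alkylation with 3-bromo-2-methylprop-1-ene give the diene sulfone F6. Ring-closing metathesis with the second-generation Hoveyda–Grubbs catalyst (H2IMes)Cl2Ru(=CH-2-i-PrOC6H4) in hot toluene at high dilution then gives 14, since the ring can hold only the cis olefin. A C11 epimer of F6 that does not close would be equilibrated with KOt-Bu and recycled.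

Step 10.
- What may go wrong: facial selectivity may be poor if the medium ring populates a second conformer that turns the other olefin face outward, and the epoxide may open under traces of acid.
- Fallback, from 15 back to 16: NBS in aqueous THF forms the bromonium ion on the exposed face and water opens it at the tertiary C13 from the other face, giving the bromohydrin F7. K2CO3 in MeOH closes the epoxide with inversion at C14, which places the oxygen on the face opposite to direct peracid attack.

Step 9.
- What may go wrong: electron transfer to the C3–Br bond may compete, with loss of bromine, or the heterogeneous reduction may stall on the hindered secondary sulfone.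
- Fallback, from 4 back to 15: 4 is converted with 2,2'-dipyridyl disulfide and Bu3P to the 2-pyridyl sulfide F8 and oxidised with (NH4)6Mo7O24/H2O2 to the 2-pyridyl sulfone F9. The annulation of step 8 with 12 gives the pyridylsulfonyl oxocene F10. Its electron-poor heteroaryl sulfone should be cleaved by SmI2 in THF/MeOH at low temperature without HMPA, conditions under which unactivated alkyl bromides are not reduced, to give 15.

Step 5.
- What may go wrong: the bromo ester may re-lactonise or isomerise from Z to E during the acidic methanolysis, and halide exchange in step 7 would then erode the difference between the two termini.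
- Fallback, replacing 8 and coming back at 10: commercial methyl 3-methylbut-2-enoate F11 is brominated under Wohl–Ziegler conditions (NBS, AIBN, PhCF3, reflux) to the known mixture of 10 and its (E) isomer F12, from which 10 is separated by chromatography or fractional distillation.

## Further compounds

F1 | step 1 | racemic 3-bromo-8-hydroxydriman-11-yl acetate (3 and its enantiomer, 1:1) | CC1(C)[C@H](Br)CC[C@]2(C)[C@@H]1CC[C@](C)(O)[C@H]2COC(C)=O.CC1(C)[C@@H](Br)CC[C@@]2(C)[C@H]1CC[C@@](C)(O)[C@@H]2COC(C)=O
F2 | step 1 | racemic 3-bromodrimane-8,11-diol (4 and its enantiomer, 1:1) | CC1(C)[C@H](Br)CC[C@]2(C)[C@@H]1CC[C@](C)(O)[C@H]2CO.CC1(C)[C@@H](Br)CC[C@@]2(C)[C@H]1CC[C@@](C)(O)[C@@H]2CO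
F3 | step 1 | (3R,5S,8S,9R,10R)-3-bromo-8-hydroxydriman-11-yl (1S,4R)-camphanate | CC1(C)[C@H](Br)CC[C@]2(C)[C@@H]1CC[C@](C)(O)[C@H]2COC(=O)[C@@]12CC[C@@](C)(C(=O)O1)C2(C)C
F4 | step 8 | (3R,5S,8S,9S,10R)-8-(allyloxy)-3-bromo-11-(phenylsulfanyl)drimane | CC1(C)[C@H](Br)CC[C@]2(C)[C@@H]1CC[C@](C)(OCC=C)[C@H]2CSc1ccccc1
F5 | step 8 | (3R,5S,8S,9S,10R)-8-(allyloxy)-3-bromo-11-(phenylsulfonyl)drimane | CC1(C)[C@H](Br)CC[C@]2(C)[C@@H]1CC[C@](C)(OCC=C)[C@H]2CS(=O)(=O)c1ccccc1
F6 | step 8 | (3R,5S,8S,9S,10R)-8-(allyloxy)-3-bromo-11-(2-methylallyl)-11-(phenylsulfonyl)drimane, C11 epimers | CC1(C)[C@H](Br)CC[C@]2(C)[C@@H]1CC[C@](C)(OCC=C)[C@H]2C(CC(C)=C)S(=O)(=O)c1ccccc1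
F7 | step 10 | (3R,5S,8S,9S,10R,13S,14S)-3,14-dibromo-8,15-epoxylabdan-13-ol | CC1(C)[C@H](Br)CC[C@]2(C)[C@@H]1CC[C@]1(C)OC[C@H](Br)[C@](O)(C)CC[C@@H]21
F8 | step 9 | (3R,5S,8S,9S,10R)-3-bromo-11-(pyridin-2-ylsulfanyl)driman-8-ol | CC1(C)[C@H](Br)CC[C@]2(C)[C@@H]1CC[C@](C)(O)[C@H]2CSc1ccccn1
F9 | step 9 | (3R,5S,8S,9S,10R)-3-bromo-11-(pyridin-2-ylsulfonyl)driman-8-ol | CC1(C)[C@H](Br)CC[C@]2(C)[C@@H]1CC[C@](C)(O)[C@H]2CS(=O)(=O)c1ccccn1
F10 | step 9 | (3R,5S,8S,9S,10R,11S,13Z)-3-bromo-8,15-epoxy-11-(pyridin-2-ylsulfonyl)labd-13-ene | CC1(C)[C@H](Br)CC[C@]2(C)[C@@H]1CC[C@]1(C)OC/C=C(C)\C[C@H](S(=O)(=O)c3ccccn3)[C@@H]21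
F11 | step 5 | methyl 3-methylbut-2-enoate | COC(=O)C=C(C)C
F12 | step 5 | methyl (E)-4-bromo-3-methylbut-2-enoate | COC(=O)/C=C(C)/CBr
A1 | alternative 1 | tricyclic oxepan-3-one: ring C of 16 without C13 and its methyl, carbonyl at C14 between C15 and C12 | CC1(C)[C@H](Br)CC[C@]2(C)[C@@H]1CC[C@]1(C)OCC(=O)CC[C@@H]21
A2 | alternative 1 | 3-bromo-8,15-epoxylabdan-14-one (eight-membered ether ketone, methyl on C13) | CC1(C)[C@H](Br)CC[C@]2(C)[C@@H]1CC[C@]1(C)OCC(=O)[C@@H](C)CC[C@@H]21
A3 | alternative 2 | (3R,5S,8S,9S,10R,13Z)-3-bromo-8-(methoxymethoxy)-14-(trimethylsilyl)-15-norlabd-13-ene | CC1(C)[C@H](Br)CC[C@]2(C)[C@@H]1CC[C@](C)(OCOC)[C@H]2CC/C(C)=C\[Si](C)(C)C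
A4 | alternative 2 | (3R,5S,8S,9S,10R,13Z)-3-bromo-8,15-epoxylabd-13-ene (same structure as 15) | CC1(C)[C@H](Br)CC[C@]2(C)[C@@H]1CC[C@]1(C)OC/C=C(C)\CC[C@@H]21
A5 | alternative 3 | tetracyclic lactol: 3-bromo-8,15-epoxy-11,15-cyclolabdan-15-ol, cis-fused at C11/C15 (either face) | CC1(C)[C@H](Br)CC[C@]2(C)[C@@H]1CC[C@]1(C)OC3(O)C[C@H](C)CC3[C@@H]21
A6 | alternative 3 | 3-bromolabdan-15,8-olide (eight-membered lactone, C15 carbonyl, methyl on C13) | CC1(C)[C@H](Br)CC[C@]2(C)[C@@H]1CC[C@]1(C)OC(=O)C[C@H](C)CC[C@@H]21
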